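## The problem

Atom labels follow the carbon chain: C1 is the alkyne CH and C15 the ethyl CH3; Oa bridges C6 and C9, Ob bridges C7 and C13.

- **Ring system.** The target is a 2,8-dioxabicyclo[5.2.1]decane. An oxocane (Ob, C7 to C13) is spanned by a tetrahydrofuran (Oa, C6, C7, C8, C9), so C7 and C9 are shared bridgeheads and their ring bonds must be cis.
- **Stereocentres.** Six are needed (6R, 7S, 9S, 10S, 12S, 13R). C6/C7 is an erythro diol pattern. The C13 ethyl group is trans to the C7–C6 bond across Ob. The C12 bromine is trans to the ethyl group. Oa on C9 and bromine on C10 are anti.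
- **What controls what.** C7 can dictate C9, because the bridge can close only on its own face, and an anti addition to a (Z)-C9=C10 alkene then fixes C10. C13 is remote from C7 and has to be reached by a relay across the ring oxygen; C12 is best taken from C13.
- **Medium ring.** An eight-membered ether is poorly made by end-to-end closure.
- **Sensitive groups.** Both secondary bromides are β to oxygen and eliminate easily. The terminal (E)-enyne does not tolerate strong base, metals or bromonium sources for long. Halogens therefore go in late and the enyne last.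
- **Enabling feature.** Once the Oa–C9 and C10–Br bonds are removed, the oxocane carries a (Z)-C9=C10 alkene. With C13 at the carbonyl level it is an unsaturated eight-membered lactone, and its C11–C12 bond is the σ-bond formed by a [3,3] shift of a six-membered cyclic ketene acetal built on the C7/C9 1,3-diol.

## Retrosynthesis

**Enyne.** Cutting C1–C2 and then C3=C4 leads from 28 through the (E)-enal 27 to the allyl-substituted bicycle 25 and crotonaldehyde 26. Olefination of a C4 aldehyde with a propargylic ylide would give E/Z mixtures. Cross-metathesis with an enal and a one-carbon homologation both preserve E geometry and do not need conditions that attack secondary bromides. Compound 25 lacks the whole sensitive terminus. The forward steps must not eliminate HBr.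

**Tetrahydrofuran.** Cutting Oa–C9 and C10–Br opens 25 to the bromo-oxocene 24, with a free C6 hydroxyl and a (Z)-C9=C10 alkene. The reverse order (tetrahydrofuran first, oxocane closed last) would require an eight-membered closure. Here the ring formed is five-membered (5-exo) and the substrate fixes both new centres: the hydroxyl reaches C9 only on the face of the C7–C6 bond, and bromine must then sit anti on C10. One ring and two stereocentres disappear. Forward, the bromonium ion has to form on the ring alkene and not on the terminal one.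

**C4–C5 bond.** Cutting C4–C5 in 24 gives epoxide 23 and vinylmagnesium bromide 5. Epoxide 23 comes from diol 21 through its primary tosylate 22, and 21 from acetonide 20. The neighbouring option (protect O5, cyclise, deprotect, displace a C5 sulfonate) costs several steps. Opening the epoxide makes the carbon–carbon bond and frees exactly the C6 hydroxyl in one operation, with no protecting group on either oxygen. Forward, epoxide opening must be faster than any reaction at the C12 bromide.

**C12 bromide.** Cutting C12–Br in 20 leads to alcohol 19, with the hydroxyl on the opposite face (cis to ethyl). The substitution is done on the monocyclic oxocene because, once the tetrahydrofuran is closed, the backside of C12 lies under the bridge. Alcohol 19 is traced to ketone 18 and on to the epimeric alcohol 17 and its silyl ether 16. The C12 oxygen is first introduced on the other face (next paragraph), and hydride reduction anti to the neighbouring ethyl group is a dependable way to turn it over.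

**C13 ethyl and C12 oxygen.** Cutting C13–C14 in 16 gives the lactol acetate 15, made from silyloxy lactone 13 through the aluminium hemiacetal 14, and an ethyl nucleophile. Cutting C12–O gives lactone 10 by way of hydroxy lactone 12 and enolate 11. The order of bond formation at C13 decides its configuration. Adding ethyl to the lactone and reducing the hemiketal delivers hydride last and leads to the 2,8-cis ether. The target has ethyl trans to the C7–C6 bond, so the carbon nucleophile must be delivered last, to the hydrogen-substituted oxocarbenium ion. The silyl ether on C12 lies on the face of the C7–C6 bond and blocks the same face. Lactone 10 has neither the C12 nor the C13 stereocentre.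

**Key disconnection.** Cutting C11–C12 of 10 and reconnecting C9 to oxygen gives the 2-methylidene-4-vinyl-1,3-dioxane 9, the methylenation product of cyclic carbonate 8. Lactonisation of a seco acid or ring-closing metathesis would close the eight-membered ring end to end. The sigmatropic shift grows it out of a six-membered ring and places the Z alkene where the later bromoetherification needs it. The precursor has no medium ring, and its C9 configuration is irrelevant. Forward, the carbonate must be methylenated without consuming the product lactone.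

**Chiral pool.** Carbonate 8 is the carbonyl derivative (from carbonyldiimidazole 7) of 1,3-diol 6. Cutting C9–C10 of 6 gives vinylmagnesium bromide 5 and β-hydroxy aldehyde 4. Compound 4 is 2-deoxy-D-ribose 1 with its terminal diol as acetonide, reached through dithioacetals 2 and 3. The sugar supplies C5 to C9 with C6 and C7 already in the required (6R,7S) configuration. A route from a three-carbon chiral aldehyde would have to create C7.

## Roads not taken

Alternative 1: The cut is through C8–C9 and Oa–C6, a [3+2] annulation of the allylic silane A1 (C5 to C8, silicon on C6) with the α-benzyloxy aldehyde A2 (C9 to C15). Forward, SnCl4 chelates A2, A1 attacks through C8, silicon migrates from C6 to C7 and the C9 oxygen closes on C6. The product is the 2,5-trans tetrahydrofuran A3, with silicon as a masked C7 hydroxyl.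
- Merits: the route is convergent. The ring and C6, C7 and C9 appear in one step from two small fragments, with C10 set by chelation control, faster than any sugar route.
- Weak points:
  - The oxocane must be closed last by attack of the C7 oxygen on the C12=C13 alkene. This 8-endo bromoetherification competes with the 7-exo mode, and nothing selects the alkene face, so C12 and C13 are uncontrolled.
  - Unmasking the C–Si bond (Fleming–Tamao oxidation) needs electrophilic oxidants that the C12=C13 alkene does not tolerate.
  - In A3 the benzyloxy group on C10 occupies the position of the final bromine, so the halogen would have to enter with net retention.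
- Comparison: Alternative 1 is better in convergence and in how quickly the tetrahydrofuran stereocentres appear. The chosen plan sets against this a medium ring made by ring expansion, a last ring closed 5-exo under substrate control, and two bromines that enter by stereospecific steps.

Alternative 2: The cut is the C9–C10 bond of the oxocane. Substrate A4 is a 2-deoxyfuranosyl 2-pyridyl sulfone (the tetrahydrofuran) whose O7 already carries the C10 to C15 arm ending in the C10 aldehyde. SmI2 (divalent samarium) cleaves the sulfone, and the anomeric organosamarium adds to the aldehyde in a Barbier closure to give the bicyclic alcohol A5.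
- Merits:
  - C6 and C7 come from the same sugar as in the chosen plan, but the furanose is used directly as the tetrahydrofuran.
  - Either anomer serves, since the bridge can form only cis to O7.
  - The missing C8 oxygen excludes β-elimination.
  - The whole bicycle appears in one carbon–carbon bond formation.
- Weak points:
  - A4 requires an ether between two secondary carbons (C7–Ob–C13, with C13 defined), a poor intermolecular etherification.
  - The eight-membered closure is end to end, and the C10 carbinol configuration has no control element.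
  - A5 needs two hydroxyl-to-bromide inversions (C10 and C12) on a rigid bridged skeleton, where backside attack is hindered and elimination is easy.
- Comparison: Alternative 2 is potentially shorter and more convergent. The chosen plan pays with a long linear sequence. In return Ob is the sugar oxygen throughout, no medium ring is closed end to end, C10–Br is installed directly with its configuration, and the one inversion is done on the flexible monocycle.

Alternative 3: The cut is the C6–C7 bond. Substrate A6 is the complete oxocane (both bromines and the ethyl group in place) with a C7 carboxylic acid and a β-alkoxyacrylate on Oa. Under [Ir(dF(CF3)ppy)2(dtbbpy)]PF6 (a trivalent iridium photocatalyst) and visible light the carboxylate is oxidised and loses CO2. The α-alkoxy C7 radical adds 5-exo to the acrylate to give the bicyclic ester A7.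
- Merits: the conditions are mild and neutral and tolerate alkyl bromides. C7 needs no defined configuration before the step. The C4 ester is a more direct handle for the enyne than the allyl group of the chosen plan.
- Weak points:
  - A6 is no simpler than the target. A 2,8-trans oxocane with five substituents is the real problem and stays unsolved.
  - C6 depends on the facial course of the radical addition. The usual preference of β-alkoxyacrylate cyclisations is the 2,5-cis tetrahydrofuran, whereas the target has C5 and C10 trans across Oa.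
- Comparison: Alternative 3 has the better end game and functional-group tolerance. The chosen plan takes C6 and C7 from the sugar with no selectivity question and supplies a way to build the oxocane, which Alternative 3 presupposes.

Key step: step 6

Remark on the chemistry: atom labels C1 to C15, Oa and Ob are those of the target; C9 is formed as both epimers in step 4 and carried as such through 6, 8 and 9 (it becomes trigonal in step 6), and the acetal carbon of 14 and 15 is likewise a mixture, so the SMILES of these five compounds leave that one centre open.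

## Route

Step 1
Reactants: 1 2-deoxy-D-ribose
Product: 2 (2R,3S)-5,5-bis(ethylsulfanyl)pentane-1,2,3-triol
Conditions: EtSH, conc. HCl, 0 °C
Reagents that add atoms: ethanethiol, CCS
Why: Acid-catalysed dithioacetal formation on the aldose opens the lactol to the acyclic chain and masks C9; the two carbinol centres (later C7 and C6) are not involved.

Step 2
Reactants: 2 dithioacetal triol
Product: 3 (1S)-1-[(4R)-2,2-dimethyl-1,3-dioxolan-4-yl]-3,3-bis(ethylsulfanyl)propan-1-ol
Conditions: Me2C(OMe)2, TsOH (cat.), acetone, 0 °C
Reagents that add atoms: 2,2-dimethoxypropane, COC(C)(C)OC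
Why: Acetonide formation under equilibrating conditions favours the terminal dioxolane over the cis-4,5-disubstituted dioxolane and the six-membered ketal, so O5 and O6 are blocked and O7 stays free.

Step 3
Reactants: 3 acetonide dithioacetal
Product: 4 (3S)-3-[(4R)-2,2-dimethyl-1,3-dioxolan-4-yl]-3-hydroxypropanal
Conditions: I2, NaHCO3, acetone–H2O, 0 °C
Reagents that add atoms: water, O
Why: Iodine-promoted hydrolysis of the dithioacetal at buffered pH releases the aldehyde without touching the acetonide; the β-hydroxy aldehyde is taken on crude to avoid dehydration.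

Step 4
Reactants: 4 β-hydroxy aldehyde; 5 vinylmagnesium bromide
Product: 6 (3RS,5S)-5-[(4R)-2,2-dimethyl-1,3-dioxolan-4-yl]pent-1-ene-3,5-diol
Conditions: CH2=CHMgBr (3.5 equiv), THF, −78 → 0 °C
Reagents that add atoms: none
Why: Grignard addition to the aldehyde; the first equivalent turns the β-hydroxyl into a magnesium alkoxide, a poor leaving group, so addition should outrun elimination. Both C9 epimers are formed and both are used, because C9 loses its configuration in step 6.

Step 5
Reactants: 6 1,3-diol; 7 1,1'-carbonyldiimidazole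
Product: 8 (4RS,6S)-6-[(4R)-2,2-dimethyl-1,3-dioxolan-4-yl]-4-ethenyl-1,3-dioxan-2-one
Conditions: CDI, THF, rt → 60 °C
Reagents that add atoms: none
Why: Double acyl substitution on the carbonyl donor closes the six-membered cyclic carbonate across the only two free hydroxyls (O7 and O9).

Step 6
Reactants: 8 cyclic carbonate
Product: 10 (5Z,8S)-8-[(4R)-2,2-dimethyl-1,3-dioxolan-4-yl]-3,4,7,8-tetrahydro-2H-oxocin-2-one, via ketene acetal 9 (not isolated)
Conditions: Cp2TiMe2 (2.2 equiv), toluene, 110 °C, dark
Reagents that add atoms: dimethyltitanocene Cp2TiMe2, C[Ti](C)(C1C=CC=C1)C1C=CC=C1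
Why: On heating, Cp2TiMe2 loses methane to give the titanium methylidene Cp2Ti=CH2, which adds across the carbonate C=O and fragments to the 2-methylidene-1,3-dioxane 9 and titanocene oxide (carbonyl methylenation). Compound 9 then undergoes a Claisen rearrangement at the same temperature: with the vinyl group axial on the dioxane, C12 and C11 meet in a chair-like six-atom array, the C11–C12 bond forms, the allylic C9–O bond breaks and that oxygen becomes the lactone carbonyl. The closest known reaction type is the ring-expanding Claisen rearrangement of 2-methylidene-4-vinyl cyclic acetals generated in situ from cyclic carbonates, established for seven- to nine-membered lactones. The eight-membered ring is closed by two-carbon ring expansion of the six-membered acetal, not by end-to-end cyclisation, so no high dilution is required. No stereocentre is formed; C9 becomes trigonal, so both C9 epimers of 8 should converge on 10, the anti epimer through a chair with the C7 substituent equatorial and the syn epimer more slowly. The step needs Z geometry at C9=C10 and chemoselective methylenation: the geometry is imposed because C8 and C11 both lie in the new eight-membered ring, and attack on the product lactone is limited by using close to two equivalents of reagent and stopping at full conversion of 8. C6, C7 and the acetonide are spectators.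

Step 7
Reactants: 10 oxocenone
Product: 12 (3S,5Z,8S)-3-hydroxy-8-[(4R)-2,2-dimethyl-1,3-dioxolan-4-yl]-3,4,7,8-tetrahydro-2H-oxocin-2-one, via potassium enolate 11 (not isolated)
Conditions: KN(SiMe3)2, THF, −78 °C; then 2-(phenylsulfonyl)-3-phenyloxaziridine, −78 °C; aq. NH4Cl
Reagents that add atoms: 2-(phenylsulfonyl)-3-phenyloxaziridine, O=S(=O)(N1OC1c1ccccc1)c1ccccc1
Why: Enolate hydroxylation with an N-sulfonyloxaziridine (Davis oxidation); the oxidant should take the exposed outer face of the tub-shaped enolate, placing the hydroxyl cis to the C7–C6 bond, the sense established for oxocin-2-ones substituted next to the ring oxygen. This provisional C12 configuration serves to steer step 10 and is reset in step 13.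

Step 8
Reactants: 12 hydroxy lactone
Product: 13 (3S,5Z,8S)-3-[(tert-butyldimethylsilyl)oxy]-8-[(4R)-2,2-dimethyl-1,3-dioxolan-4-yl]-3,4,7,8-tetrahydro-2H-oxocin-2-one
Conditions: TBSCl, imidazole, DMF, rt
Reagents that add atoms: tert-butyldimethylsilyl chloride, CC(C)(C)[Si](C)(C)Cl
Why: Silylation of the secondary alcohol; the bulky ether survives hydride and Lewis acid and shields one face of C13.

Step 9
Reactants: 13 silyloxy lactone
Product: 15 (3S,5Z,8S)-3-[(tert-butyldimethylsilyl)oxy]-8-[(4R)-2,2-dimethyl-1,3-dioxolan-4-yl]-3,4,7,8-tetrahydro-2H-oxocin-2-yl acetate, via aluminium hemiacetal 14 (not isolated)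
Conditions: i-Bu2AlH, CH2Cl2, −78 °C; then pyridine, DMAP, Ac2O, −78 → 0 °C
Reagents that add atoms: acetic anhydride, CC(=O)OC(C)=O
Why: Reductive acetylation of a lactone: the tetrahedral aluminium hemiacetal is acetylated in situ before it can open to the hydroxy aldehyde, which an eight-membered lactol would otherwise prefer.

Step 10
Reactants: 15 lactol acetate
Product: 16 tert-butyl({(2R,3S,5Z,8S)-8-[(4R)-2,2-dimethyl-1,3-dioxolan-4-yl]-2-ethyl-3,4,7,8-tetrahydro-2H-oxocin-3-yl}oxy)dimethylsilane
Conditions: Et2Zn, Me3SiOTf, CH2Cl2, −78 °C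
Reagents that add atoms: diethylzinc, CC[Zn]CC
Why: The silyl triflate ionises the acetate to the ring oxocarbenium ion and ethyl is transferred from zinc (alkylation of an α-acetoxy ether). Hydride and carbon nucleophiles are expected to attack such cations on the same face, opposite the C7 side chain: hydride on a 2-ethyl cation gives the 2,8-cis ether, so ethyl on the 2-H cation should give the 2,8-trans arrangement required (13R). The C12 silyl ether lies on the face of the C7–C6 bond and blocks that face as well.

Step 11
Reactants: 16 silyl ether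
Product: 17 (2R,3S,5Z,8S)-8-[(4R)-2,2-dimethyl-1,3-dioxolan-4-yl]-2-ethyl-3,4,7,8-tetrahydro-2H-oxocin-3-ol
Conditions: Bu4NF, THF, 0 °C → rt
Reagents that add atoms: none
Why: Fluoride cleavage of the silyl ether; acetonide, alkene and ring ether are inert.

Step 12
Reactants: 17 alcohol (hydroxyl trans to ethyl)
Product: 18 (2R,5Z,8S)-8-[(4R)-2,2-dimethyl-1,3-dioxolan-4-yl]-2-ethyl-7,8-dihydro-2H-oxocin-3(4H)-one
Conditions: Dess–Martin periodinane, NaHCO3, CH2Cl2, 0 °C
Reagents that add atoms: none
Why: Dess–Martin oxidation under buffered, non-basic conditions should give the β,γ-unsaturated α-alkoxy ketone without moving the alkene into conjugation or epimerising C13; the ketone is used at once.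

Step 13
Reactants: 18 ketone
Product: 19 (2R,3R,5Z,8S)-8-[(4R)-2,2-dimethyl-1,3-dioxolan-4-yl]-2-ethyl-3,4,7,8-tetrahydro-2H-oxocin-3-ol
Conditions: LiBH(s-Bu)3, THF, −78 °C
Reagents that add atoms: none
Why: Bulky hydride reduction; hydride should enter anti to the adjacent C13 ethyl group, giving the alcohol cis to ethyl, the course known for 2-ethyl-oxocen-3-ones.

Step 14
Reactants: 19 alcohol (hydroxyl cis to ethyl)
Product: 20 (2R,3S,5Z,8S)-3-bromo-8-[(4R)-2,2-dimethyl-1,3-dioxolan-4-yl]-2-ethyl-3,4,7,8-tetrahydro-2H-oxocine
Conditions: CBr4, (n-C8H17)3P, 1-methylcyclohexene, toluene, 70 °C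
Reagents that add atoms: carbon tetrabromide, BrC(Br)(Br)Br
Why: Appel bromination; bromide displaces the alkoxyphosphonium group with inversion, giving the 12S bromide trans to ethyl. 1-Methylcyclohexene scavenges HBr so that the acetonide survives.

Step 15
Reactants: 20 bromo acetonide
Product: 21 (1R)-1-[(2S,4Z,7S,8R)-7-bromo-8-ethyl-3,6,7,8-tetrahydro-2H-oxocin-2-yl]ethane-1,2-diol
Conditions: AcOH–H2O (4:1), 40 °C
Reagents that add atoms: none
Why: Acid hydrolysis of the acetonide; the secondary bromide, the cis alkene and the ring ether tolerate weak aqueous acid.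

Step 16
Reactants: 21 diol
Product: 23 (2R,3S,5Z,8S)-3-bromo-2-ethyl-8-[(2R)-oxiran-2-yl]-3,4,7,8-tetrahydro-2H-oxocine, via primary tosylate 22 (not isolated)
Conditions: TsCl, Et3N, Bu2SnO (cat.), CH2Cl2, rt; then K2CO3, MeOH, 0 °C
Reagents that add atoms: none
Why: Tin-catalysed sulfonylation selects the primary hydroxyl, and mild base closes the epoxide by intramolecular Williamson displacement; C6 keeps its C–O bond and its configuration.

Step 17
Reactants: 23 epoxide; 5 vinylmagnesium bromide
Product: 24 (1R)-1-[(2S,4Z,7S,8R)-7-bromo-8-ethyl-3,6,7,8-tetrahydro-2H-oxocin-2-yl]but-3-en-1-ol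
Conditions: CH2=CHMgBr, CuI (10 mol%), THF, −40 → −20 °C
Reagents that add atoms: none
Why: Copper-catalysed Grignard opening of a terminal epoxide at the unsubstituted carbon forms C4–C5 and frees the C6 hydroxyl in one step; the hindered secondary bromide should be much slower at this temperature.

Step 18
Reactants: 24 homoallylic alcohol
Product: 25 (1S,3R,4S,6S,7S,9R)-4,6-dibromo-3-ethyl-9-(prop-2-en-1-yl)-2,8-dioxabicyclo[5.2.1]decane
Conditions: NBS, MeCN, 0 °C, dark
Reagents that add atoms: N-bromosuccinimide, O=C1CCC(=O)N1Br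
Why: Bromoetherification, 5-exo: the C6 hydroxyl can reach C9 only on the face of the C7–C6 bond (9S), and anti opening of the bromonium ion on the Z alkene puts bromine on the opposite face of C10 (10S). The terminal alkene is less nucleophilic and offers the hydroxyl only 4-exo or 5-endo modes.

Step 19
Reactants: 25 allyl bicycle; 26 (E)-but-2-enal (crotonaldehyde)
Product: 27 (2E)-4-[(1S,3R,4S,6S,7S,9R)-4,6-dibromo-3-ethyl-2,8-dioxabicyclo[5.2.1]decan-9-yl]but-2-enal
Conditions: crotonaldehyde (10 equiv), second-generation Hoveyda–Grubbs catalyst RuCl2(=CH-C6H4-2-Oi-Pr)(H2IMes) (5 mol%), CH2Cl2, 40 °C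
Reagents that add atoms: none
Why: Olefin cross-metathesis of a terminal alkene with an electron-poor partner is E-selective and driven by loss of propene; no other alkene remains in 25.

Step 20
Reactants: 27 enal
Product: 28 (1S,3R,4S,6S,7S,9R)-4,6-dibromo-3-ethyl-9-[(2E)-pent-2-en-4-yn-1-yl]-2,8-dioxabicyclo[5.2.1]decane
Conditions: Me3SiCHN2, LiN(i-Pr)2, THF, −78 °C; then 27, −78 → 0 °C
Reagents that add atoms: (trimethylsilyl)diazomethane, C[Si](C)(C)C=[N+]=[N-]
Why: Colvin rearrangement: the lithiated silyldiazomethane adds to the aldehyde, silanolate is eliminated, and the diazoalkene loses N2 to an alkylidene carbene whose 1,2-hydrogen shift gives the terminal alkyne. The E alkene is untouched, and the low temperature spares the secondary bromides.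

## Compound list

1 | 2-deoxy-D-ribose (open-chain form) | O=CC[C@H](O)[C@H](O)CO | starting material
2 | (2R,3S)-5,5-bis(ethylsulfanyl)pentane-1,2,3-triol | CCSC(SCC)C[C@H](O)[C@H](O)CO | intermediate
3 | (1S)-1-[(4R)-2,2-dimethyl-1,3-dioxolan-4-yl]-3,3-bis(ethylsulfanyl)propan-1-ol | CCSC(SCC)C[C@H](O)[C@H]1COC(C)(C)O1 | intermediate
4 | (3S)-3-[(4R)-2,2-dimethyl-1,3-dioxolan-4-yl]-3-hydroxypropanal | O=CC[C@H](O)[C@H]1COC(C)(C)O1 | intermediate
5 | vinylmagnesium bromide | C=C[Mg]Br | starting material
6 | (3RS,5S)-5-[(4R)-2,2-dimethyl-1,3-dioxolan-4-yl]pent-1-ene-3,5-diol (both C9 epimers) | C=CC(O)C[C@H](O)[C@H]1COC(C)(C)O1 | intermediate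
7 | 1,1'-carbonyldiimidazole | O=C(n1ccnc1)n1ccnc1 | starting material
8 | (4RS,6S)-6-[(4R)-2,2-dimethyl-1,3-dioxolan-4-yl]-4-ethenyl-1,3-dioxan-2-one (both C9 epimers) | O=C1OC(C=C)C[C@H](O1)[C@H]2COC(C)(C)O2 | intermediate
9 | (4RS,6S)-6-[(4R)-2,2-dimethyl-1,3-dioxolan-4-yl]-4-ethenyl-2-methylidene-1,3-dioxane (ketene acetal, formed in situ) | C=C1OC(C=C)C[C@H](O1)[C@H]2COC(C)(C)O2 | intermediate
10 | (5Z,8S)-8-[(4R)-2,2-dimethyl-1,3-dioxolan-4-yl]-3,4,7,8-tetrahydro-2H-oxocin-2-one | O=C1CC/C=C\C[C@H](O1)[C@H]2COC(C)(C)O2 | intermediate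
11 | potassium enolate of 10 (formed in situ) | [K+].[O-]C1=CC/C=C\C[C@H](O1)[C@H]2COC(C)(C)O2 | intermediate
12 | (3S,5Z,8S)-3-hydroxy-8-[(4R)-2,2-dimethyl-1,3-dioxolan-4-yl]-3,4,7,8-tetrahydro-2H-oxocin-2-one | O=C1[C@@H](O)C/C=C\C[C@H](O1)[C@H]2COC(C)(C)O2 | intermediate
13 | (3S,5Z,8S)-3-[(tert-butyldimethylsilyl)oxy]-8-[(4R)-2,2-dimethyl-1,3-dioxolan-4-yl]-3,4,7,8-tetrahydro-2H-oxocin-2-one | O=C1[C@@H](O[Si](C)(C)C(C)(C)C)C/C=C\C[C@H](O1)[C@H]2COC(C)(C)O2 | intermediate
14 | diisobutylaluminium hemiacetal of 13 (formed in situ, both C13 epimers) | CC(C)C[Al](CC(C)C)OC1[C@@H](O[Si](C)(C)C(C)(C)C)C/C=C\C[C@H](O1)[C@H]2COC(C)(C)O2 | intermediate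
15 | (3S,5Z,8S)-3-[(tert-butyldimethylsilyl)oxy]-8-[(4R)-2,2-dimethyl-1,3-dioxolan-4-yl]-3,4,7,8-tetrahydro-2H-oxocin-2-yl acetate (both anomers) | CC(=O)OC1[C@@H](O[Si](C)(C)C(C)(C)C)C/C=C\C[C@H](O1)[C@H]2COC(C)(C)O2 | intermediate
16 | tert-butyl({(2R,3S,5Z,8S)-8-[(4R)-2,2-dimethyl-1,3-dioxolan-4-yl]-2-ethyl-3,4,7,8-tetrahydro-2H-oxocin-3-yl}oxy)dimethylsilane | CC[C@@H]1[C@@H](O[Si](C)(C)C(C)(C)C)C/C=C\C[C@H](O1)[C@H]2COC(C)(C)O2 | intermediate
17 | (2R,3S,5Z,8S)-8-[(4R)-2,2-dimethyl-1,3-dioxolan-4-yl]-2-ethyl-3,4,7,8-tetrahydro-2H-oxocin-3-ol | CC[C@@H]1[C@@H](O)C/C=C\C[C@H](O1)[C@H]2COC(C)(C)O2 | intermediate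
18 | (2R,5Z,8S)-8-[(4R)-2,2-dimethyl-1,3-dioxolan-4-yl]-2-ethyl-7,8-dihydro-2H-oxocin-3(4H)-one | CC[C@@H]1C(=O)C/C=C\C[C@H](O1)[C@H]2COC(C)(C)O2 | intermediate
19 | (2R,3R,5Z,8S)-8-[(4R)-2,2-dimethyl-1,3-dioxolan-4-yl]-2-ethyl-3,4,7,8-tetrahydro-2H-oxocin-3-ol | CC[C@@H]1[C@H](O)C/C=C\C[C@H](O1)[C@H]2COC(C)(C)O2 | intermediate
20 | (2R,3S,5Z,8S)-3-bromo-8-[(4R)-2,2-dimethyl-1,3-dioxolan-4-yl]-2-ethyl-3,4,7,8-tetrahydro-2H-oxocine | CC[C@@H]1[C@@H](Br)C/C=C\C[C@H](O1)[C@H]2COC(C)(C)O2 | intermediate
21 | (1R)-1-[(2S,4Z,7S,8R)-7-bromo-8-ethyl-3,6,7,8-tetrahydro-2H-oxocin-2-yl]ethane-1,2-diol | CC[C@@H]1[C@@H](Br)C/C=C\C[C@H](O1)[C@H](O)CO | intermediate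
22 | (2R)-2-[(2S,4Z,7S,8R)-7-bromo-8-ethyl-3,6,7,8-tetrahydro-2H-oxocin-2-yl]-2-hydroxyethyl 4-methylbenzenesulfonate (formed in situ) | CC[C@@H]1[C@@H](Br)C/C=C\C[C@H](O1)[C@H](O)COS(=O)(=O)c1ccc(C)cc1 | intermediate
23 | (2R,3S,5Z,8S)-3-bromo-2-ethyl-8-[(2R)-oxiran-2-yl]-3,4,7,8-tetrahydro-2H-oxocine | CC[C@@H]1[C@@H](Br)C/C=C\C[C@H](O1)[C@H]2CO2 | intermediate
24 | (1R)-1-[(2S,4Z,7S,8R)-7-bromo-8-ethyl-3,6,7,8-tetrahydro-2H-oxocin-2-yl]but-3-en-1-ol | CC[C@@H]1[C@@H](Br)C/C=C\C[C@H](O1)[C@H](O)CC=C | intermediate
25 | (1S,3R,4S,6S,7S,9R)-4,6-dibromo-3-ethyl-9-(prop-2-en-1-yl)-2,8-dioxabicyclo[5.2.1]decane | C=CC[C@H]1O[C@H]2C[C@@H]1O[C@H](CC)[C@@H](Br)C[C@@H]2Br | intermediate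
26 | (E)-but-2-enal (crotonaldehyde) | C/C=C/C=O | starting material
27 | (2E)-4-[(1S,3R,4S,6S,7S,9R)-4,6-dibromo-3-ethyl-2,8-dioxabicyclo[5.2.1]decan-9-yl]but-2-enal | O=C/C=C/C[C@H]1O[C@H]2C[C@@H]1O[C@H](CC)[C@@H](Br)C[C@@H]2Br | intermediate
28 | (1S,3R,4S,6S,7S,9R)-4,6-dibromo-3-ethyl-9-[(2E)-pent-2-en-4-yn-1-yl]-2,8-dioxabicyclo[5.2.1]decane | C#C/C=C/C[C@H]1O[C@H]2C[C@@H]1O[C@H](CC)[C@@H](Br)C[C@@H]2Br | target

## Step count and least certain steps

Total: 20 steps. Longest linear sequence: 20 steps, from 1 to 28.

**Step 6 (key step).** The most likely failure is over-reaction: the titanium methylidene also methylenates the lactone carbonyl of 10 as it accumulates. The syn epimer of 8 also needs a less favourable geometry and rearranges slowly, so its ketene acetal is exposed longer to hydrolysis. The fallback reaches the same ketene acetal without titanium. It sets out from diol 6 and returns at lactone 10. Diol 6 is acetalised with (phenylselanyl)acetaldehyde diethyl acetal (PPTS, toluene, 80 °C) to the 2-[(phenylselanyl)methyl]-1,3-dioxane F1. Oxidation with NaIO4 (NaHCO3, MeOH–H2O) gives the selenoxide F2. Heating F2 with DBU in xylene (140 °C) eliminates benzeneselenenic acid to give 9, which rearranges to 10.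

**Step 10.** The most likely failure is poor facial selectivity in the addition to the flexible eight-membered oxocarbenium ion, since both control elements are inferred by analogy. Transannular capture of the cation by the C9=C10 alkene and loss of the acetonide under the silyl triflate are further risks. The fallback sets C13 by a tether from the C12 oxygen instead of by the ring. It sets out from hydroxy lactone 12 and returns at alcohol 19.
- The C12 hydroxyl is inverted first: Tf2O and pyridine give the triflate F3, and KNO2 with 18-crown-6 in DMF (Lattrell–Dax inversion) gives the C12-epimeric hydroxy lactone F4.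
- Silylation (Et3SiCl, imidazole) gives the triethylsilyl ether F5, and methylenation (Cp2Ti(μ-Cl)(μ-CH2)AlMe2, pyridine, THF–toluene, −40 °C → rt) gives the exocyclic enol ether F6.
- Bu4NF frees the allylic alcohol F7, and (HMe2Si)2NH converts it into the hydrodimethylsilyl ether F8.
- Intramolecular hydrosilylation (Pt2[(CH2=CHSiMe2)2O]3, cat.) closes F8 to the cis-fused oxasilolane F9. This puts C14 cis to the C12 oxygen, the known sense of this five-membered-ring delivery.
- Tamao oxidation (H2O2, KF, KHCO3) gives the diol F10.
- Tosylation of the primary hydroxyl (TsCl, pyridine) gives the tosylate F11, and Me2CuLi turns CH2OTs into the ethyl group, arriving at 19.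

**Step 13.** The most likely failures are erosion of facial selectivity in the reduction, and enolisation of ketone 18 (epimerisation at C13 or migration of the alkene into conjugation) before hydride arrives. The fallback replaces the facial choice by a stereospecific substitution. It sets out from alcohol 17 and returns at 19. Mitsunobu reaction of 17 (4-nitrobenzoic acid, PPh3, diisopropyl azodicarboxylate, toluene) gives the inverted 4-nitrobenzoate F12, and methanolysis (K2CO3, MeOH) gives 19.

**Step 18.** The most likely failures are competing bromonium formation on the terminal alkene and transannular capture of the ring bromonium ion by Ob, leading to oxonium-derived rearrangement products. The fallback closes the tetrahydrofuran before any side-chain alkene exists. It sets out from diol 21 and returns at 25.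
- Selective silylation of the primary hydroxyl (t-BuPh2SiCl, imidazole) gives the silyl ether F13.
- NBS in MeCN gives the bicyclic dibromide silyl ether F14.
- Bu4NF buffered with AcOH gives the primary alcohol F15.
- Tf2O with 2,6-lutidine at −78 °C gives the triflate F16.
- Displacement with CH2=CHMgBr and CuI (cat.) at −78 °C gives 25.

**Step 20.** The most likely failure is base-induced loss of HBr from one of the secondary bromides, caused by the lithiated diazomethane or residual amide. The fallback builds the enyne without strong base. It sets out from 25 and returns at 28.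
- Ozonolysis (O3, CH2Cl2, −78 °C; PPh3) gives the aldehyde F17.
- Takai olefination (CrCl2, divalent chromium, with CHI3 in THF) gives the (E)-vinyl iodide F18.
- Sonogashira coupling with ethynyltrimethylsilane (Pd(PPh3)4, zerovalent palladium; CuI; i-Pr2NH) gives the silylated enyne F19.
- K2CO3 in MeOH removes silicon to give 28.

**Step 4.** The most likely failure is dehydration or retro-aldol loss of the unprotected β-hydroxy aldehyde 4 before or during the addition. The fallback carries O7 protected. It sets out from 3 and returns at 6.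
- Silylation (TBSCl, imidazole) gives the silyl ether F20.
- Hydrolysis of the dithioacetal (I2, NaHCO3, aqueous acetone) gives the aldehyde F21.
- Addition of CH2=CHMgBr gives the allylic alcohol F22.
- Bu4NF gives 6.

## Further compounds

F1 | step 6 | (4RS,6S)-6-[(4R)-2,2-dimethyl-1,3-dioxolan-4-yl]-4-ethenyl-2-[(phenylselanyl)methyl]-1,3-dioxane (C2 and C4 epimers) | c1ccccc1[Se]CC2OC(C=C)C[C@H](O2)[C@H]3COC(C)(C)O3
F2 | step 6 | selenoxide of F1 | O=[Se](c1ccccc1)CC2OC(C=C)C[C@H](O2)[C@H]3COC(C)(C)O3
F3 | step 10 | trifluoromethanesulfonate of 12 | O=C1[C@@H](OS(=O)(=O)C(F)(F)F)C/C=C\C[C@H](O1)[C@H]2COC(C)(C)O2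
F4 | step 10 | (3R,5Z,8S)-3-hydroxy-8-[(4R)-2,2-dimethyl-1,3-dioxolan-4-yl]-3,4,7,8-tetrahydro-2H-oxocin-2-one (C12 epimer of 12) | O=C1[C@H](O)C/C=C\C[C@H](O1)[C@H]2COC(C)(C)O2
F5 | step 10 | triethylsilyl ether of F4 | O=C1[C@H](O[Si](CC)(CC)CC)C/C=C\C[C@H](O1)[C@H]2COC(C)(C)O2
F6 | step 10 | triethyl({(3R,5Z,8S)-8-[(4R)-2,2-dimethyl-1,3-dioxolan-4-yl]-2-methylidene-3,4,7,8-tetrahydro-2H-oxocin-3-yl}oxy)silane | C=C1[C@H](O[Si](CC)(CC)CC)C/C=C\C[C@H](O1)[C@H]2COC(C)(C)O2
F7 | step 10 | (3R,5Z,8S)-8-[(4R)-2,2-dimethyl-1,3-dioxolan-4-yl]-2-methylidene-3,4,7,8-tetrahydro-2H-oxocin-3-ol | C=C1[C@H](O)C/C=C\C[C@H](O1)[C@H]2COC(C)(C)O2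
F8 | step 10 | dimethylsilyl (Si–H) ether of F7 | C=C1[C@H](O[SiH](C)C)C/C=C\C[C@H](O1)[C@H]2COC(C)(C)O2
F9 | step 10 | cis-fused 2,2-dimethyl-1,2-oxasilolane spanning O12 and C14 | C[Si]3(C)C[C@@H]1[C@H](O3)C/C=C\C[C@H](O1)[C@H]2COC(C)(C)O2
F10 | step 10 | (2R,3R,5Z,8S)-8-[(4R)-2,2-dimethyl-1,3-dioxolan-4-yl]-2-(hydroxymethyl)-3,4,7,8-tetrahydro-2H-oxocin-3-ol | OC[C@@H]1[C@H](O)C/C=C\C[C@H](O1)[C@H]2COC(C)(C)O2
F11 | step 10 | primary 4-methylbenzenesulfonate of F10 | Cc1ccc(cc1)S(=O)(=O)OC[C@@H]1[C@H](O)C/C=C\C[C@H](O1)[C@H]2COC(C)(C)O2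
F12 | step 13 | (2R,3R,5Z,8S)-8-[(4R)-2,2-dimethyl-1,3-dioxolan-4-yl]-2-ethyl-3,4,7,8-tetrahydro-2H-oxocin-3-yl 4-nitrobenzoate | CC[C@@H]1[C@H](OC(=O)c3ccc(cc3)[N+](=O)[O-])C/C=C\C[C@H](O1)[C@H]2COC(C)(C)O2
F13 | step 18 | primary tert-butyldiphenylsilyl ether of 21 | CC[C@@H]1[C@@H](Br)C/C=C\C[C@H](O1)[C@H](O)CO[Si](c1ccccc1)(c1ccccc1)C(C)(C)C
F14 | step 18 | tert-butyl{[(1S,3R,4S,6S,7S,9R)-4,6-dibromo-3-ethyl-2,8-dioxabicyclo[5.2.1]decan-9-yl]methoxy}diphenylsilane | CC(C)(C)[Si](c1ccccc1)(c1ccccc1)OC[C@H]1O[C@H]2C[C@@H]1O[C@H](CC)[C@@H](Br)C[C@@H]2Br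
F15 | step 18 | [(1S,3R,4S,6S,7S,9R)-4,6-dibromo-3-ethyl-2,8-dioxabicyclo[5.2.1]decan-9-yl]methanol | OC[C@H]1O[C@H]2C[C@@H]1O[C@H](CC)[C@@H](Br)C[C@@H]2Br
F16 | step 18 | trifluoromethanesulfonate of F15 | O=S(=O)(OC[C@H]1O[C@H]2C[C@@H]1O[C@H](CC)[C@@H](Br)C[C@@H]2Br)C(F)(F)F
F17 | step 20 | 2-[(1S,3R,4S,6S,7S,9R)-4,6-dibromo-3-ethyl-2,8-dioxabicyclo[5.2.1]decan-9-yl]acetaldehyde | O=CC[C@H]1O[C@H]2C[C@@H]1O[C@H](CC)[C@@H](Br)C[C@@H]2Br
F18 | step 20 | (1S,3R,4S,6S,7S,9R)-4,6-dibromo-3-ethyl-9-[(2E)-3-iodoprop-2-en-1-yl]-2,8-dioxabicyclo[5.2.1]decane | I/C=C/C[C@H]1O[C@H]2C[C@@H]1O[C@H](CC)[C@@H](Br)C[C@@H]2Br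
F19 | step 20 | C1-trimethylsilyl derivative of 28 | C[Si](C)(C)C#C/C=C/C[C@H]1O[C@H]2C[C@@H]1O[C@H](CC)[C@@H](Br)C[C@@H]2Br
F20 | step 4 | tert-butyldimethylsilyl ether of 3 | CCSC(SCC)C[C@H](O[Si](C)(C)C(C)(C)C)[C@H]1COC(C)(C)O1
F21 | step 4 | (3S)-3-[(tert-butyldimethylsilyl)oxy]-3-[(4R)-2,2-dimethyl-1,3-dioxolan-4-yl]propanal | O=CC[C@H](O[Si](C)(C)C(C)(C)C)[C@H]1COC(C)(C)O1
F22 | step 4 | (3RS,5S)-5-[(tert-butyldimethylsilyl)oxy]-5-[(4R)-2,2-dimethyl-1,3-dioxolan-4-yl]pent-1-en-3-ol | C=CC(O)C[C@H](O[Si](C)(C)C(C)(C)C)[C@H]1COC(C)(C)O1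
A1 | alternative 1 | tert-butyl{[(2R)-2-[dimethyl(phenyl)silyl]but-3-en-1-yl]oxy}diphenylsilane | CC(C)(C)[Si](c1ccccc1)(c1ccccc1)OC[C@H]([Si](C)(C)c1ccccc1)C=C
A2 | alternative 1 | (2S,4E)-2-(benzyloxy)hept-4-enal | O=C[C@@H](OCc1ccccc1)C/C=C/CC
A3 | alternative 1 | 2,5-trans tetrahydrofuran with PhMe2Si on C7, benzyloxy on C10, (E)-C12=C13 alkene and C5 silyl ether | CC(C)(C)[Si](c1ccccc1)(c1ccccc1)OC[C@H]1O[C@H]([C@@H](OCc2ccccc2)C/C=C/CC)C[C@@H]1[Si](C)(C)c1ccccc1
A4 | alternative 2 | 2-deoxyfuranosyl 2-pyridyl sulfone (either anomer) carrying on O7 the C10 to C15 arm as C10 aldehyde and C12 silyl ether | CC(C)(C)[Si](c1ccccc1)(c1ccccc1)OC[C@H]1OC(S(=O)(=O)c2ccccn2)C[C@@H]1O[C@H](CC)[C@H](O[Si](C)(C)C(C)(C)C)CC=O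
A5 | alternative 2 | bicyclic C10 alcohol with C12 tert-butyldimethylsilyl ether and C5 tert-butyldiphenylsilyl ether | CC(C)(C)[Si](c1ccccc1)(c1ccccc1)OC[C@H]1O[C@H]2C[C@@H]1O[C@H](CC)[C@H](O[Si](C)(C)C(C)(C)C)C[C@H]2O
A6 | alternative 3 | oxocane C7 carboxylic acid (C7 epimers) with Oa as methyl (E)-β-alkoxyacrylate, bromine on C10 and C12, ethyl on C13 | COC(=O)/C=C/O[C@H]1CC(C(=O)O)O[C@H](CC)[C@@H](Br)C[C@@H]1Br
A7 | alternative 3 | methyl 2-(4,6-dibromo-3-ethyl-2,8-dioxabicyclo[5.2.1]decan-9-yl)acetate | COC(=O)C[C@H]1O[C@H]2C[C@@H]1O[C@H](CC)[C@@H](Br)C[C@@H]2Br
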